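**Retrosynthetic overview**

- Feature: in ring B of the trans-decalin, the ring-fusion methine C5 sits next to the quaternary angular carbon C10, and the carbinol-bearing C7 lies two atoms from C5 (C5–C6–C7). With C3 oxygenated in ring A, this pattern maps onto a 1,7,9-decatriene: diene C2=C3–C4=C5, tether C6–C9 carrying C7, and dienophile C10=C1 holding the future angular methyl as CO2Me on C10.
- Late disconnections: silyl groups; the benzyl–vinyl bond of one allyl group (Stille); the biaryl bond (Suzuki–Miyaura); the C3–O–aryl bond (SNAr of the axial C3 alkoxide on 3-bromo-4-fluorobenzaldehyde); C10–CH3 back to CO2Me; C3–CH3 back to the C3 ketone.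
- Key disconnection: C5–C10 and C1–C2 by an intramolecular Diels–Alder reaction. Rings A and B form together in that one step, and both arene rings are bought.
- Triene: (R)-limonene is hydrated and silylated, then its ring alkene is cleaved. This gives a CH2CHO arm (to enone, then 2-silyloxydiene) and a methyl ketone arm (to enol triflate, then 2-alkylacrylate). Limonene C4 becomes C7 and is the only stereocentre bought.

Key step: step 10

Remark: bicyclic compounds carry decalin numbering (C3 oxygenated carbon, C5 ring-fusion CH, C7 side-chain carbon, C10 angular carbon; ring A = C1–C5 and C10, ring B = C5–C10); β is the face of the C10 substituent and α the opposite face; acyclic compounds carry chain numbering.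

Step 1
Reactants: 1 (R)-(+)-limonene
Product: 3 (R)-α-terpineol, via acetoxymercurial 2 (not isolated)
Conditions: Hg(OAc)2 (1.0 equiv), THF/H2O 1:1, 23 °C; then 3 M NaOH, NaBH4, 0 °C
Reagents that add atoms: water, SMILES O
Why: Oxymercuration–demercuration (Markovnikov hydration) takes the unhindered 1,1-disubstituted isopropenyl alkene much faster than the trisubstituted ring alkene when one equivalent of Hg(OAc)2 is used, and the stereocentre (future C7) is a spectator.

Step 2
Reactants: 3 (R)-α-terpineol
Product: 4 (R)-α-terpinyl triethylsilyl ether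
Conditions: Et3SiOTf, 2,6-lutidine, CH2Cl2, 0 °C
Reagents that add atoms: triethylsilyl triflate, SMILES CC[Si](CC)(CC)OS(=O)(=O)C(F)(F)F
Why: Silylation of the hindered tertiary alcohol by a silyl triflate with a non-nucleophilic base gives a tertiary silyl ether that withstands base, hydride and brief fluoride exposure yet leaves with excess fluoride at the end.

Step 3
Reactants: 4 (R)-α-terpinyl triethylsilyl ether
Product: 6 (3R)-6-oxo-3-[2-(triethylsilyloxy)propan-2-yl]heptanal, via secondary ozonide 5 (not isolated)
Conditions: O3, CH2Cl2, −78 °C; then PPh3, −78 → 23 °C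
Reagents that add atoms: ozone, SMILES [O-][O+]=O
Why: Ozonolysis with reductive work-up cleaves the only alkene into a methyl ketone arm and an aldehyde arm, and the stereocentre is β to both carbonyl groups and so cannot epimerise.

Step 4
Reactants: 6 (3R)-6-oxo-3-[2-(triethylsilyloxy)propan-2-yl]heptanal
Product: 7 (5R)-7,7-dimethoxy-5-[2-(triethylsilyloxy)propan-2-yl]heptan-2-one
Conditions: HC(OMe)3, CeCl3·7H2O (cat), MeOH, 0 → 23 °C
Reagents that add atoms: trimethyl orthoformate, SMILES COC(OC)OC
Why: Chemoselective acetalisation under the mild Lewis acid CeCl3 converts the aldehyde much faster than the methyl ketone and does not solvolyse the tertiary silyl ether.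

Step 5
Reactants: 7 (5R)-7,7-dimethoxy-5-[2-(triethylsilyloxy)propan-2-yl]heptan-2-one
Product: 9 (5R)-7,7-dimethoxy-5-[2-(triethylsilyloxy)propan-2-yl]hept-1-en-2-yl triflate, via lithium enolate 8 (not isolated)
Conditions: LiN(iPr)2 (1.15 equiv), THF, −78 °C, slow addition of 7; then N-(5-chloro-2-pyridyl)bis(trifluoromethanesulfonimide), −78 → −20 °C
Reagents that add atoms: N-(5-chloro-2-pyridyl)bis(trifluoromethanesulfonimide), SMILES O=S(=O)(N(c1ccc(Cl)cn1)S(=O)(=O)C(F)(F)F)C(F)(F)F
Why: Kinetic enolate formation at the methyl group by a hindered amide base, followed by O-sulfonylation with a triflimide that already reacts at −78 °C so that the enolate cannot equilibrate, gives the terminal 1-alken-2-yl triflate.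

Step 6
Reactants: 9 (5R)-7,7-dimethoxy-5-[2-(triethylsilyloxy)propan-2-yl]hept-1-en-2-yl triflate
Product: 10 methyl (5R)-7,7-dimethoxy-2-methylidene-5-[2-(triethylsilyloxy)propan-2-yl]heptanoate
Conditions: Pd(OAc)2 (5 mol %), PPh3 (10 mol %), CO (1 atm), MeOH, Et3N, DMF, 23 → 40 °C
Reagents that add atoms: carbon monoxide, SMILES [C-]#[O+]; methanol, SMILES CO
Why: Palladium-catalysed alkoxycarbonylation of a vinyl triflate (oxidative addition, CO insertion, methanolysis of the acylpalladium) places the ester on the carbon that becomes C10 and leaves the acetal and silyl ether alone.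

Step 7
Reactants: 10 methyl (5R)-7,7-dimethoxy-2-methylidene-5-[2-(triethylsilyloxy)propan-2-yl]heptanoate
Product: 12 methyl (5R)-2-methylidene-7-oxo-5-[2-(triethylsilyloxy)propan-2-yl]heptanoate, via lutidinium salt 11 (not isolated)
Conditions: Et3SiOTf (2 equiv), 2,6-lutidine (3 equiv), CH2Cl2, 0 °C; then H2O
Reagents that add atoms: water, SMILES O
Why: Acetal cleavage under weakly basic conditions works because the silyl triflate ionises one methoxy group, 2,6-lutidine traps the oxocarbenium ion as a salt and water hydrolyses that salt to the aldehyde, so no protic acid meets the tertiary silyl ether.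

Step 8
Reactants: 12 methyl (5R)-2-methylidene-7-oxo-5-[2-(triethylsilyloxy)propan-2-yl]heptanoate; 13 dimethyl (2-oxopropyl)phosphonate
Product: 14 methyl (5R,7E)-2-methylidene-9-oxo-5-[2-(triethylsilyloxy)propan-2-yl]dec-7-enoate
Conditions: LiCl, iPr2NEt, MeCN, 23 °C
Reagents that add atoms: none
Why: Horner–Wadsworth–Emmons olefination with a stabilised β-ketophosphonate under LiCl/amine conditions is E-selective through reversible addition and is mild enough for the enolisable aldehyde and the acrylate.

Step 9
Reactants: 14 methyl (5R,7E)-2-methylidene-9-oxo-5-[2-(triethylsilyloxy)propan-2-yl]dec-7-enoate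
Product: 15 methyl (5R,7E)-9-(tert-butyldimethylsilyloxy)-2-methylidene-5-[2-(triethylsilyloxy)propan-2-yl]deca-7,9-dienoate
Conditions: tBuMe2SiOTf, Et3N, CH2Cl2, 0 °C; chromatography on Et3N-deactivated silica
Reagents that add atoms: tert-butyldimethylsilyl triflate, SMILES CC(C)(C)[Si](C)(C)OS(=O)(=O)C(F)(F)F
Why: Soft enolisation (O-silylation of the enone, then removal of an α′-methyl proton by Et3N) gives the cross-conjugated 2-silyloxy-1,3-diene with the E alkene retained, and the acrylate has no α-hydrogen to enolise.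

Step 10
Reactants: 15 methyl (5R,7E)-9-(tert-butyldimethylsilyloxy)-2-methylidene-5-[2-(triethylsilyloxy)propan-2-yl]deca-7,9-dienoate
Product: 16 methyl (5S,7R,10R)-3-(tert-butyldimethylsilyloxy)-7β-[2-(triethylsilyloxy)propan-2-yl]-trans-octal-3-ene-10β-carboxylate (5α-H; C3=C4 silyl enol ether)
Conditions: toluene (0.01 M), BHT (0.1 equiv), base-washed sealed tube, 175 °C
Reagents that add atoms: none
Why: This is a thermal, concerted but asynchronous suprafacial [4+2] cycloaddition in which the nucleophilic terminus C2 of the diene C2=C3–C4=C5 bonds to the acrylate β-carbon C1 while C5 bonds to C10, and its closest known type is the type 1 intramolecular Diels–Alder reaction of 1,7,9-decatrienes that carry the activating ester on the internal dienophile carbon. Ring A (C1–C5 and C10) closes as the new cyclohexene of the cycloaddition, and ring B (C5–C10) closes in the fused mode as the six-membered ring spanned by the four-carbon tether C6–C9 when C5–C10 forms. For C10 relative to C5, ester and tether are geminal on C10, so the ester-endo transition state holds the tether exo, and with the E alkene C4=C5 this places CO2Me and H5 on opposite faces, which is the trans fusion. For C5 and C10 relative to C7, the tether folds as a chair in which the very large C(CH3)2OSiEt3 group stays equatorial, so one diene face is reached and 5S,10R follow from 7R. The step needs regio-, facial and endo/exo selectivity: the first is fixed by tether length and reinforced by donor–acceptor polarity (1,4 relation of OSi and CO2Me), the second by the C7 anchor, and the third rests only on the endo preference of the ester and is the weak point. The resulting silyl enol ether marks C3 as the latent ketone.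

Step 11
Reactants: 16 trans-fused silyl enol ether ester
Product: 17 methyl (5S,7R,10R)-3-oxo-7β-[2-(triethylsilyloxy)propan-2-yl]-trans-decalin-10β-carboxylate
Conditions: Bu4NF (1.05 equiv), AcOH (1.1 equiv), THF, −20 → 0 °C
Reagents that add atoms: none
Why: Fluoride-induced desilylation of the silyl enol ether, whose enolate is a far better leaving group than a tertiary alkoxide, frees the C3 ketone with acetic acid as proton source while the hindered triethylsilyl ether stays, and C5 is β to the carbonyl and not at risk.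

Step 12
Reactants: 17 methyl (5S,7R,10R)-3-oxo-7β-[2-(triethylsilyloxy)propan-2-yl]-trans-decalin-10β-carboxylate
Product: 18 methyl (3R,5S,7R,10R)-3α-hydroxy-3β-methyl-7β-[2-(triethylsilyloxy)propan-2-yl]-trans-decalin-10β-carboxylate
Conditions: MeTi(OiPr)3 (3 equiv), hexane/CH2Cl2, −20 → 23 °C; then H2O
Reagents that add atoms: methyltitanium triisopropoxide, SMILES C[Ti](OC(C)C)(OC(C)C)OC(C)C
Why: Organotitanium carbonyl methylation is chemoselective for the ketone over the ester, and the bulky reagent attacks the chair cyclohexanone along the equatorial (β) trajectory away from the axial hydrogens at C1 and C5, which sets C3 with equatorial CH3 and axial 3α-OH.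

Step 13
Reactants: 18 methyl (3R,5S,7R,10R)-3α-hydroxy-3β-methyl-7β-[2-(triethylsilyloxy)propan-2-yl]-trans-decalin-10β-carboxylate
Product: 19 (3R,5S,7R,10R)-10β-(hydroxymethyl)-3β-methyl-7β-[2-(triethylsilyloxy)propan-2-yl]-trans-decalin-3α-ol
Conditions: LiAlH4, THF, 0 → 40 °C; H2O quench
Reagents that add atoms: none
Why: Hydride reduction of the hindered angular ester by LiAlH4 gives the neopentyl primary alcohol and affects neither the silyl ether nor any stereocentre.

Step 14
Reactants: 19 (3R,5S,7R,10R)-10β-(hydroxymethyl)-3β-methyl-7β-[2-(triethylsilyloxy)propan-2-yl]-trans-decalin-3α-ol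
Product: 20 primary methanesulfonate of 19 (C10–CH2OMs; 3α-OH free)
Conditions: MsCl (1.1 equiv), Et3N, CH2Cl2, −10 °C
Reagents that add atoms: methanesulfonyl chloride, SMILES CS(=O)(=O)Cl
Why: Sulfonylation through the sulfene pathway takes the primary hydroxyl group and leaves the axial tertiary one untouched.

Step 15
Reactants: 20 primary methanesulfonate
Product: 21 (3R,5S,7R,10S)-3β,10β-dimethyl-7β-[2-(triethylsilyloxy)propan-2-yl]-trans-decalin-3α-ol
Conditions: LiEt3BH (5 equiv), THF, 65 °C; H2O quench
Reagents that add atoms: none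
Why: SN2 hydride displacement of a primary sulfonate by the highly nucleophilic LiEt3BH, the usual choice for neopentyl positions, turns CH2OMs into the angular methyl, and the 3α-alkoxide lies on the face opposite to C10–CH2 so it cannot close an ether.

Step 16
Reactants: 21 (3R,5S,7R,10S)-3β,10β-dimethyl-7β-[2-(triethylsilyloxy)propan-2-yl]-trans-decalin-3α-ol; 22 3-bromo-4-fluorobenzaldehyde
Product: 24 3-bromo-4-{[(3R,5S,7R,10S)-3β,10β-dimethyl-7β-[2-(triethylsilyloxy)propan-2-yl]-trans-decalin-3α-yl]oxy}benzaldehyde, via potassium alkoxide 23 (not isolated)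
Conditions: KH (1.3 equiv), 18-crown-6, THF, 0 → 23 °C; then 22 (1.5 equiv), 23 → 50 °C
Reagents that add atoms: none
Why: Nucleophilic aromatic substitution by addition–elimination through a Meisenheimer complex displaces the fluoride that is para to CHO and ortho to Br, the C3–O bond is never broken so C3 keeps its configuration, and addition of the hindered alkoxide to the aldehyde is reversible.

Step 17
Reactants: 25 4-bromophenol
Product: 26 1-(allyloxy)-4-bromobenzene
Conditions: allyl bromide, K2CO3, acetone, 56 °C
Reagents that add atoms: allyl bromide, SMILES C=CCBr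
Why: Williamson ether synthesis of a phenoxide with a reactive allylic halide.

Step 18
Reactants: 26 1-(allyloxy)-4-bromobenzene
Product: 27 2-allyl-4-bromophenol
Conditions: N,N-diethylaniline, 200 °C
Reagents that add atoms: none
Why: Aromatic Claisen rearrangement ([3,3] shift, then tautomerisation) delivers the allyl group to one of two equivalent ortho positions with bromine already para to oxygen, which avoids electrophilic bromination in the presence of an allylphenol.

Step 19
Reactants: 27 2-allyl-4-bromophenol
Product: 28 (2-allyl-4-bromophenoxy)triisopropylsilane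
Conditions: iPr3SiCl, imidazole, DMF, 23 °C
Reagents that add atoms: triisopropylsilyl chloride, SMILES CC(C)[Si](Cl)(C(C)C)C(C)C
Why: Phenol silylation gives an aryl triisopropylsilyl ether that survives the aqueous base of the cross-coupling and leaves with fluoride in the last step.

Step 20
Reactants: 28 (2-allyl-4-bromophenoxy)triisopropylsilane
Product: 30 2-[3-allyl-4-(triisopropylsilyloxy)phenyl]-4,4,5,5-tetramethyl-1,3,2-dioxaborolane, via aryllithium 29 (not isolated)
Conditions: n-BuLi, THF, −78 °C; then 2-isopropoxy-4,4,5,5-tetramethyl-1,3,2-dioxaborolane, −78 → 23 °C; H2O quench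
Reagents that add atoms: 2-isopropoxy-4,4,5,5-tetramethyl-1,3,2-dioxaborolane, SMILES CC(C)OB1OC(C)(C)C(C)(C)O1
Why: Bromine–lithium exchange at −78 °C outruns deprotonation of the benzylic allylic CH2, and the aryllithium is borylated by displacement of isopropoxide.

Step 21
Reactants: 24 bromoaryl ether aldehyde; 30 arylboronate
Product: 31 3-[3-allyl-4-(triisopropylsilyloxy)phenyl]-4-{[(3R,5S,7R,10S)-3β,10β-dimethyl-7β-[2-(triethylsilyloxy)propan-2-yl]-trans-decalin-3α-yl]oxy}benzaldehyde
Conditions: Pd(OAc)2 (5 mol %), SPhos (10 mol %), K3PO4, toluene/H2O 10:1, 80 °C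
Reagents that add atoms: none
Why: Suzuki–Miyaura cross-coupling with a bulky electron-rich biarylphosphine copes with the bromide ortho to the large tertiary alkoxy group and tolerates the aldehyde, the allyl group and both silyl ethers.

Step 22
Reactants: 31 biaryl aldehyde
Product: 32 the corresponding benzylic alcohol (CHO replaced by CH2OH)
Conditions: NaBH4, THF/MeOH, 0 °C
Reagents that add atoms: none
Why: Borohydride carbonyl reduction touches only the aldehyde.

Step 23
Reactants: 32 benzylic alcohol
Product: 33 the corresponding benzylic bromide (CH2OH replaced by CH2Br), used without storage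
Conditions: CBr4, PPh3, CH2Cl2, 0 °C
Reagents that add atoms: carbon tetrabromide, SMILES BrC(Br)(Br)Br
Why: The Appel reaction converts the primary benzylic alcohol to the bromide under neutral conditions that spare the acid-labile tertiary alkyl aryl ether.

Step 24
Reactants: 33 benzylic bromide
Product: 34 bis-silyl ether of the target (C11 OSiEt3; phenol OSi(iPr)3; both allyl groups in place)
Conditions: tributyl(vinyl)stannane, Pd(PPh3)4 (5 mol %), THF, 65 °C
Reagents that add atoms: tributyl(vinyl)stannane, SMILES C=C[Sn](CCCC)(CCCC)CCCC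
Why: Stille coupling of a benzylic bromide with a vinylstannane builds the allyl group from a benzyl and a vinyl carbon, so the alkene is terminal by construction, and it runs without base.

Step 25
Reactants: 34 bis-silyl ether of the target
Product: 35 CNP0342687.1 (3R,5S,7R,10S)
Conditions: Bu4NF (5 equiv), THF, 23 → 45 °C; AcOH quench
Reagents that add atoms: none
Why: Global fluoride desilylation removes the aryl triisopropylsilyl ether at once and the tertiary triethylsilyl ether on warming, and the absence of strong acid protects the tertiary alkyl aryl ether and both allyl groups.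

**Compound list**

1 | (R)-(+)-limonene | CC1=CC[C@@H](CC1)C(C)=C | starting material
2 | acetoxymercurial of 1 (C–HgOAc on the former =CH2; tertiary OH; carbinol centre unassigned) | CC1=CC[C@@H](CC1)C(C)(O)C[Hg]OC(C)=O | intermediate
3 | (R)-α-terpineol | CC1=CC[C@@H](CC1)C(C)(C)O | intermediate
4 | (R)-α-terpinyl triethylsilyl ether | CC1=CC[C@@H](CC1)C(C)(C)O[Si](CC)(CC)CC | intermediate
5 | secondary ozonide of 4 (7,8,9-trioxabicyclo[4.2.1]nonane; ozonide carbons unassigned) | CC12CC[C@H](CC(OO1)O2)C(C)(C)O[Si](CC)(CC)CC | intermediate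
6 | (3R)-6-oxo-3-[2-(triethylsilyloxy)propan-2-yl]heptanal | O=CC[C@@H](CCC(C)=O)C(C)(C)O[Si](CC)(CC)CC | intermediate
7 | (5R)-7,7-dimethoxy-5-[2-(triethylsilyloxy)propan-2-yl]heptan-2-one | COC(OC)C[C@@H](CCC(C)=O)C(C)(C)O[Si](CC)(CC)CC | intermediate
8 | terminal lithium enolate of 7 | COC(OC)C[C@@H](CCC(=C)O[Li])C(C)(C)O[Si](CC)(CC)CC | intermediate
9 | (5R)-7,7-dimethoxy-5-[2-(triethylsilyloxy)propan-2-yl]hept-1-en-2-yl triflate | COC(OC)C[C@@H](CCC(=C)OS(=O)(=O)C(F)(F)F)C(C)(C)O[Si](CC)(CC)CC | intermediate
10 | methyl (5R)-7,7-dimethoxy-2-methylidene-5-[2-(triethylsilyloxy)propan-2-yl]heptanoate | COC(OC)C[C@@H](CCC(=C)C(=O)OC)C(C)(C)O[Si](CC)(CC)CC | intermediate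
11 | 1-(1-methoxyalkyl)-2,6-lutidinium triflate from 10 (N,O-acetal carbon unassigned) | COC(C[C@@H](CCC(=C)C(=O)OC)C(C)(C)O[Si](CC)(CC)CC)[n+]1c(C)cccc1C.[O-]S(=O)(=O)C(F)(F)F | intermediate
12 | methyl (5R)-2-methylidene-7-oxo-5-[2-(triethylsilyloxy)propan-2-yl]heptanoate | O=CC[C@@H](CCC(=C)C(=O)OC)C(C)(C)O[Si](CC)(CC)CC | intermediate
13 | dimethyl (2-oxopropyl)phosphonate | COP(=O)(CC(C)=O)OC | starting material
14 | methyl (5R,7E)-2-methylidene-9-oxo-5-[2-(triethylsilyloxy)propan-2-yl]dec-7-enoate | CC(=O)/C=C/C[C@@H](CCC(=C)C(=O)OC)C(C)(C)O[Si](CC)(CC)CC | intermediate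
15 | methyl (5R,7E)-9-(tert-butyldimethylsilyloxy)-2-methylidene-5-[2-(triethylsilyloxy)propan-2-yl]deca-7,9-dienoate | C=C(O[Si](C)(C)C(C)(C)C)/C=C/C[C@@H](CCC(=C)C(=O)OC)C(C)(C)O[Si](CC)(CC)CC | intermediate
16 | methyl (5S,7R,10R)-3-(tert-butyldimethylsilyloxy)-7β-[2-(triethylsilyloxy)propan-2-yl]-trans-octal-3-ene-10β-carboxylate | CC(C)(C)[Si](C)(C)OC1CC[C@]2(C(=O)OC)CC[C@@H](C(C)(C)O[Si](CC)(CC)CC)C[C@H]2C=1 | intermediate
17 | methyl (5S,7R,10R)-3-oxo-7β-[2-(triethylsilyloxy)propan-2-yl]-trans-decalin-10β-carboxylate | O=C1CC[C@]2(C(=O)OC)CC[C@@H](C(C)(C)O[Si](CC)(CC)CC)C[C@H]2C1 | intermediate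
18 | methyl (3R,5S,7R,10R)-3α-hydroxy-3β-methyl-7β-[2-(triethylsilyloxy)propan-2-yl]-trans-decalin-10β-carboxylate | O[C@]1(C)CC[C@]2(C(=O)OC)CC[C@@H](C(C)(C)O[Si](CC)(CC)CC)C[C@H]2C1 | intermediate
19 | (3R,5S,7R,10R)-10β-(hydroxymethyl)-3β-methyl-7β-[2-(triethylsilyloxy)propan-2-yl]-trans-decalin-3α-ol | O[C@]1(C)CC[C@]2(CO)CC[C@@H](C(C)(C)O[Si](CC)(CC)CC)C[C@H]2C1 | intermediate
20 | primary methanesulfonate of 19 | O[C@]1(C)CC[C@]2(COS(C)(=O)=O)CC[C@@H](C(C)(C)O[Si](CC)(CC)CC)C[C@H]2C1 | intermediate
21 | (3R,5S,7R,10S)-3β,10β-dimethyl-7β-[2-(triethylsilyloxy)propan-2-yl]-trans-decalin-3α-ol | O[C@]1(C)CC[C@]2(C)CC[C@@H](C(C)(C)O[Si](CC)(CC)CC)C[C@H]2C1 | intermediate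
22 | 3-bromo-4-fluorobenzaldehyde | O=Cc1ccc(F)c(Br)c1 | starting material
23 | potassium 3α-alkoxide of 21 | [K+].[O-][C@]1(C)CC[C@]2(C)CC[C@@H](C(C)(C)O[Si](CC)(CC)CC)C[C@H]2C1 | intermediate
24 | 3-bromo-4-(decalin-3α-yloxy)benzaldehyde (decalin part as in 21) | O=Cc1ccc(O[C@]2(C)CC[C@]3(C)CC[C@@H](C(C)(C)O[Si](CC)(CC)CC)C[C@H]3C2)c(Br)c1 | intermediate
25 | 4-bromophenol | Oc1ccc(Br)cc1 | starting material
26 | 1-(allyloxy)-4-bromobenzene | C=CCOc1ccc(Br)cc1 | intermediate
27 | 2-allyl-4-bromophenol | C=CCc1cc(Br)ccc1O | intermediate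
28 | (2-allyl-4-bromophenoxy)triisopropylsilane | C=CCc1cc(Br)ccc1O[Si](C(C)C)(C(C)C)C(C)C | intermediate
29 | [3-allyl-4-(triisopropylsilyloxy)phenyl]lithium | C=CCc1cc([Li])ccc1O[Si](C(C)C)(C(C)C)C(C)C | intermediate
30 | 2-[3-allyl-4-(triisopropylsilyloxy)phenyl]-4,4,5,5-tetramethyl-1,3,2-dioxaborolane | C=CCc1cc(B2OC(C)(C)C(C)(C)O2)ccc1O[Si](C(C)C)(C(C)C)C(C)C | intermediate
31 | biaryl aldehyde (decalin part as in 21) | O=Cc1ccc(O[C@]2(C)CC[C@]3(C)CC[C@@H](C(C)(C)O[Si](CC)(CC)CC)C[C@H]3C2)c(-c2ccc(O[Si](C(C)C)(C(C)C)C(C)C)c(CC=C)c2)c1 | intermediate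
32 | biaryl benzylic alcohol | OCc1ccc(O[C@]2(C)CC[C@]3(C)CC[C@@H](C(C)(C)O[Si](CC)(CC)CC)C[C@H]3C2)c(-c2ccc(O[Si](C(C)C)(C(C)C)C(C)C)c(CC=C)c2)c1 | intermediate
33 | biaryl benzylic bromide | BrCc1ccc(O[C@]2(C)CC[C@]3(C)CC[C@@H](C(C)(C)O[Si](CC)(CC)CC)C[C@H]3C2)c(-c2ccc(O[Si](C(C)C)(C(C)C)C(C)C)c(CC=C)c2)c1 | intermediate
34 | bis-silyl ether of the target | C=CCc1ccc(O[C@]2(C)CC[C@]3(C)CC[C@@H](C(C)(C)O[Si](CC)(CC)CC)C[C@H]3C2)c(-c2ccc(O[Si](C(C)C)(C(C)C)C(C)C)c(CC=C)c2)c1 | intermediate
35 | CNP0342687.1: 2-{(3R,5S,7R,10S)-3α-[(3',5-diallyl-4'-hydroxybiphenyl-2-yl)oxy]-3β,10β-dimethyl-trans-decalin-7β-yl}propan-2-ol | C=CCc1ccc(O[C@]2(C)CC[C@]3(C)CC[C@@H](C(C)(C)O)C[C@H]3C2)c(-c2ccc(O)c(CC=C)c2)c1 | target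

Total step count: 25. Longest linear sequence: 21 (steps 1–16 and 21–25). Steps 17–20 form the convergent boronate branch.

**Steps most likely to fail**

**Step 10.** The endo preference of a 2-alkylacrylate ester is modest at the temperature needed. Tether-endo folding may therefore compete and erode the trans/cis ring-fusion selectivity.
- The fallback stops relying on kinetic endo/exo control and resets C5 afterwards. It sets out from 16, taken as the mixture of ring-fusion isomers.
- The chair-folded cis adduct has the same C7 and C10 configuration as 16 and differs only at C5.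
- Saegusa–Ito oxidation with Pd(OAc)2 in MeCN/DMSO converts every isomer into the C4=C5 enone methyl (7R,10R)-3-oxo-7β-[2-(triethylsilyloxy)propan-2-yl]octal-4-ene-10β-carboxylate F1, which erases C5.
- Dissolving-metal reduction follows (Li, 2.2 equiv, NH3/THF, tBuOH 1 equiv, −78 °C, NH4Cl quench; lithium is kept limiting so the hindered ester is spared).
- Axial protonation of C5 then gives the trans-fused ketone, and the route is rejoined at 17.

**Step 16.** Substitution by the hindered axial tertiary alkoxide may be slow. Its reversible addition to the formyl group could then drain into hydride transfer of the Tishchenko or Cannizzaro type, consuming both partners.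
- The fallback sets out from 21, deprotonated to 23 as before, and uses a carbonyl-free acceptor, 3-bromo-4-fluorobenzonitrile, in THF with 18-crown-6.
- The same addition–elimination gives the nitrile 3-bromo-4-(decalin-3α-yloxy)benzonitrile F2.
- Partial reduction with iBu2AlH (toluene, −78 °C) and hydrolytic work-up with aqueous citric acid restores the aldehyde oxidation level, and the route is rejoined at 24.

**Step 15.** Hydride may attack sulfur instead of the shielded neopentyl carbon, so that S–O cleavage returns the alcohol.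
- The fallback replaces the polar displacement by a radical C–O scission that is insensitive to neopentyl hindrance (Barton–McCombie deoxygenation). It sets out from 19.
- 1,1'-Thiocarbonyldiimidazole with DMAP in THF at 60 °C acylates only the primary hydroxyl group to give the O-neopentyl imidazole-1-carbothioate F3.
- Bu3SnH with AIBN in refluxing toluene delivers the angular methyl group, and the route is rejoined at 21.

**Further compounds**

F1 | step 10 | methyl (7R,10R)-3-oxo-7β-[2-(triethylsilyloxy)propan-2-yl]octal-4-ene-10β-carboxylate | O=C1CC[C@]2(C(=O)OC)CC[C@@H](C(C)(C)O[Si](CC)(CC)CC)CC2=C1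
F2 | step 16 | 3-bromo-4-{[(3R,5S,7R,10S)-3β,10β-dimethyl-7β-[2-(triethylsilyloxy)propan-2-yl]-trans-decalin-3α-yl]oxy}benzonitrile | N#Cc1ccc(O[C@]2(C)CC[C@]3(C)CC[C@@H](C(C)(C)O[Si](CC)(CC)CC)C[C@H]3C2)c(Br)c1
F3 | step 15 | O-{[(3R,5S,7R,10R)-3α-hydroxy-3β-methyl-7β-[2-(triethylsilyloxy)propan-2-yl]-trans-decalin-10β-yl]methyl} imidazole-1-carbothioate | O[C@]1(C)CC[C@]2(COC(=S)n3ccnc3)CC[C@@H](C(C)(C)O[Si](CC)(CC)CC)C[C@H]2C1
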